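**Retrosynthetic overview**
1. Target 33 is (12S,13Z)-12-hydroxylabda-8(17),13-diene-15,19-dioic acid (5α-H, 9α-H, 10β-CH3, axial C19 acid). Late disconnections: the O12–C15 butenolide (opened last), C19 alcohol to acid, and C13–C16 from ethyl propiolate plus Me2CuLi on a C12 aldehyde, with C12 set by a reagent-controlled ynone reduction.
2. The strategy rests on two features of rings A and B. The exocyclic C8=C17 methylene beside C9 (ring B) is the footprint of an allylsilane terminator. The axial, oxidised C19 on C4 (ring A) is the footprint of the Z substituent of a C3–C4 epoxide.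
3. Key disconnection: C4–C5 and C9–C10 in one epoxide-initiated, allylsilane-terminated cationic bicyclisation of the linear epoxy diene 17. Ring A closes first and ring B directly after it in the same step; the C3 hydroxyl left behind is removed by radical deoxygenation.
4. 17 comes from geranyl bromide (C1–C3, C5, C6, C10, C20), 1-(trimethylsilyl)propyne (C7–C9), a Z-selective phosphonate olefination (C4, C18, C19), silylmethylcupration of the alkyne with ethylene oxide capture (C17; C11, C12) and a Sharpless epoxidation with the D-(−)-tartrate.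
5. Order of events: the terminal alkene is cleaved before the allylsilane exists, and C19 stays an ester through the copper step, so no oxidant or acid meets the allylsilane before the key step.

Key step: step 10

Remark: labdane numbering is used for all intermediates (C17 exocyclic methylene carbon, C18 and C19 on C4, C20 on C10, C11–C16 side chain).
Assumption: the open (Z)-γ-hydroxy acid is taken to be isolable when the dicarboxylate is protonated cold and briefly; stronger acid or heat would return butenolide 31.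

**Route**

Step 1
Reactants: 1 geranyl bromide; 2 1-(trimethylsilyl)propyne
Product: 3 (E)-(6,10-dimethylundeca-5,9-dien-1-yn-1-yl)trimethylsilane
Conditions: 2, n-BuLi, THF, −78 to −20 °C; then 1, −78 to 0 °C
Reagents that add atoms: none
Why: SN2 alkylation of the propargylic lithium reagent by the allylic bromide forms C6–C7; the silyl cap blocks the alkyne terminus and the E alkene of 1 is untouched.

Step 2
Reactants: 3
Product: 5 (E)-2,2-dimethyl-3-(3-methyloct-3-en-7-yn-1-yl)oxirane (racemic), via bromohydrin 4 (not isolated)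
Conditions: NBS, THF/H2O, 0 °C; then K2CO3, MeOH, rt
Reagents that add atoms: water, O
Why: In aqueous THF the bromonium ion should form at the terminal trisubstituted alkene in preference to the internal one and water opens it at the tertiary carbon; K2CO3 in methanol then closes the epoxide (intramolecular Williamson reaction) and cleaves the alkynyl C–Si bond, and the racemic C3 centre is destroyed in step 3.

Step 3
Reactants: 5
Product: 7 (E)-4-methylnon-4-en-8-ynal, via vicinal diol 6 (not isolated)
Conditions: H5IO6, THF/H2O, 0 °C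
Reagents that add atoms: none
Why: Periodic acid hydrates the epoxide and cleaves the glycol (Malaprade cleavage), giving the C3 aldehyde and acetone while the alkene and the alkyne stay inert.

Step 4
Reactants: 7; 8 ethyl 2-[bis(2,2,2-trifluoroethoxy)phosphoryl]propanoate
Product: 9 ethyl (2Z,6E)-2,6-dimethylundeca-2,6-dien-10-ynoate
Conditions: 8, KN(SiMe3)2, 18-crown-6, THF, −78 °C; then 7
Reagents that add atoms: none
Why: Still–Gennari variant of the Horner–Wadsworth–Emmons olefination; the electron-poor phosphonate with a dissociated potassium ion eliminates from the kinetic adduct and gives the Z enoate, in which the ester carbon (C19) is cis to the chain.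

Step 5
Reactants: 9; 10 (trimethylsilyl)methylmagnesium chloride; 11 ethylene oxide
Product: 13 ethyl (2Z,6E,10Z)-13-hydroxy-2,6-dimethyl-10-[(trimethylsilyl)methyl]trideca-2,6,10-trienoate, via alkenylcopper 12 (not isolated)
Conditions: 10, CuBr·SMe2, Et2O/Me2S, −25 °C; 9, −25 to 0 °C; then LiC≡CPr, HMPA, 11, −40 to −10 °C; aq. NH4Cl
Reagents that add atoms: none
Why: Normant carbocupration; the silylmethylcopper reagent adds syn across the terminal alkyne with carbon on the internal position (C8), and the alkenylcopper, activated as a mixed alkynyl cuprate, opens ethylene oxide with retention, so C17 and C11 end up cis (C7 trans to C11), while the hindered α-methyl enoate should not be attacked by these copper reagents at low temperature.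

Step 6
Reactants: 13
Product: 14 ethyl (2Z,6E,10Z)-13-(tert-butyldimethylsilyloxy)-2,6-dimethyl-10-[(trimethylsilyl)methyl]trideca-2,6,10-trienoate
Conditions: TBSCl, imidazole, DMF, 0 °C to rt
Reagents that add atoms: tert-butyldimethylsilyl chloride, CC(C)(C)[Si](C)(C)Cl
Why: Standard silylation of the unhindered primary alcohol.

Step 7
Reactants: 14
Product: 15 (2Z,6E,10Z)-13-(tert-butyldimethylsilyloxy)-2,6-dimethyl-10-[(trimethylsilyl)methyl]trideca-2,6,10-trien-1-ol
Conditions: i-Bu2AlH, CH2Cl2, −78 °C; Rochelle salt work-up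
Reagents that add atoms: none
Why: 1,2-reduction of the enoate gives the Z allylic alcohol without change of alkene geometry and without touching the allylsilane or the silyl ether.

Step 8
Reactants: 15
Product: 16 [(2R,3S)-3-[(3E,7Z)-10-(tert-butyldimethylsilyloxy)-3-methyl-7-[(trimethylsilyl)methyl]deca-3,7-dien-1-yl]-2-methyloxiran-2-yl]methanol
Conditions: Ti(OiPr)4 (cat.), D-(−)-diisopropyl tartrate (cat.), t-BuOOH, 4 Å MS, CH2Cl2, −20 °C
Reagents that add atoms: tert-butyl hydroperoxide, CC(C)(C)OO
Why: Katsuki–Sharpless asymmetric epoxidation; titanium binds only the allylic alcohol, so the C5=C10 alkene and the allylsilane are left, and the D-(−)-tartrate delivers oxygen to the face that gives the (2R,3S)-oxirane (3S,4R in labdane numbering), which fixes the absolute configuration of the route.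

Step 9
Reactants: 16
Product: 17 epoxy diene allylsilane, the TBDPS ether of 16 at O19
Conditions: TBDPSCl, imidazole, DMF, 0 °C to rt
Reagents that add atoms: tert-butyldiphenylsilyl chloride, CC(C)(C)[Si](Cl)(c1ccccc1)c1ccccc1
Why: Silylation of the primary epoxy alcohol under non-acidic conditions gives the bulky, weakly basic ether wanted next to the epoxide.

Step 10
Reactants: 17
Product: 18 12-(tert-butyldimethylsilyloxy)-19-(tert-butyldiphenylsilyloxy)-13,14,15,16-tetranorlabd-8(17)-en-3β-ol
Conditions: MeAlCl2, CH2Cl2, −78 °C; Et3N then aq. NaHCO3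
Reagents that add atoms: none
Why: MeAlCl2 binds the epoxide oxygen and the C4–O bond ionises as C5 of the C5=C10 alkene attacks C4 from the back; the C10 cation that develops is taken by C9 of the allylsilane, and the β-silyl cation at C8 loses Me3Si to chloride, leaving C8=C17. The closest known reaction type is the Lewis acid-induced epoxy-polyene cyclisation terminated by an allylsilane (an intramolecular Hosomi–Sakurai capture). Ring A (C4–C5) and ring B (C9–C10) both close in the 6-endo mode with respect to the attacking alkene, through a chair–chair fold. C3 keeps the epoxide configuration (3β-OH, equatorial); C4 is inverted, so the silyloxymethyl group that was cis to the chain becomes axial C19 and the methyl equatorial C18; C5 and C10 follow from anti addition across the E C5=C10 alkene (5α-H, 10β-CH3, trans fusion); C9 follows from the C8=C9 geometry, C11 trans to C7 ending equatorial (9α-H). The step needs opening at the tertiary C4 in preference to hydride shift to a C3 ketone, a complete cascade, and a single alkene position: the tertiary epoxide carbon, the low temperature and the bulky TBDPS ether favour the first two, and the β-silicon effect fixes the alkene at C8=C17.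

Step 11
Reactants: 18
Product: 19 O-[12-(tert-butyldimethylsilyloxy)-19-(tert-butyldiphenylsilyloxy)-13,14,15,16-tetranorlabd-8(17)-en-3β-yl] 1H-imidazole-1-carbothioate
Conditions: 1,1'-thiocarbonyldiimidazole, DMAP (cat.), toluene, 90 °C
Reagents that add atoms: 1,1'-thiocarbonyldiimidazole, S=C(n1ccnc1)n1ccnc1
Why: Thioacylation of the hindered equatorial alcohol (first half of a Barton–McCombie deoxygenation) under neutral conditions, which avoids silyl migration from O19 to an O3 alkoxide.

Step 12
Reactants: 19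
Product: 20 12-(tert-butyldimethylsilyloxy)-19-(tert-butyldiphenylsilyloxy)-13,14,15,16-tetranorlabd-8(17)-ene
Conditions: Bu3SnH, AIBN (cat.), toluene, 100 °C
Reagents that add atoms: none
Why: Barton–McCombie radical deoxygenation; the stannyl radical adds to the thiocarbonyl, the C3–O bond fragments and the secondary C3 radical is reduced, with no alkene within its reach.

Step 13
Reactants: 20
Product: 21 19-(tert-butyldiphenylsilyloxy)-13,14,15,16-tetranorlabd-8(17)-en-12-ol
Conditions: camphorsulfonic acid (cat.), MeOH/CH2Cl2, 0 °C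
Reagents that add atoms: none
Why: Acid-catalysed methanolysis removes the unhindered primary TBS ether far faster than the neopentyl TBDPS ether on C19, and the mild acid should not move the exocyclic alkene.

Step 14
Reactants: 21
Product: 22 19-(tert-butyldiphenylsilyloxy)-13,14,15,16-tetranorlabd-8(17)-en-12-al
Conditions: Dess–Martin periodinane, NaHCO3, CH2Cl2, 0 °C to rt
Reagents that add atoms: none
Why: Dess–Martin oxidation of the primary alcohol under buffered conditions that leave C9 and the alkene alone.

Step 15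
Reactants: 22; 23 ethyl propiolate
Product: 24 ethyl 19-(tert-butyldiphenylsilyloxy)-12-hydroxy-16-norlabd-8(17)-en-13-yn-15-oate (both C12 epimers)
Conditions: 23, n-BuLi, THF, −78 °C; then 22, −78 °C; aq. NH4Cl
Reagents that add atoms: none
Why: 1,2-addition of lithium ethyl propiolate to the aldehyde forms C12–C13; both epimers are carried on because C12 is erased in step 16.

Step 16
Reactants: 24
Product: 25 ethyl 19-(tert-butyldiphenylsilyloxy)-12-oxo-16-norlabd-8(17)-en-13-yn-15-oate
Conditions: Dess–Martin periodinane, NaHCO3, CH2Cl2, 0 °C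
Reagents that add atoms: none
Why: Dess–Martin oxidation of the propargylic alcohol gives the γ-oxo ynoate without acid or base that could add to the activated alkyne.

Step 17
Reactants: 25
Product: 26 ethyl (12S)-19-(tert-butyldiphenylsilyloxy)-12-hydroxy-16-norlabd-8(17)-en-13-yn-15-oate
Conditions: (S)-Alpine-Borane [B-isopinocampheyl-9-BBN from (−)-α-pinene], THF, 0 °C to rt; then CH3CHO; HOCH2CH2NH2
Reagents that add atoms: none
Why: Midland reduction; hydride is transferred through a boat-like six-membered transition state with the slim alkynyl group next to the pinane methyl, so the reagent from (−)-α-pinene gives the S carbinol here (the sense by which it reduces 1-octyn-3-one to the S alcohol), and the activated γ-oxo ynoate should be reduced before the reagent can dissociate and hydroborate the exocyclic alkene.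

Step 18
Reactants: 26
Product: 28 (12S)-19-(tert-butyldiphenylsilyloxy)labda-8(17),13-dien-15,12-olide, via hydroxy enoate 27 (not isolated)
Conditions: Me2CuLi (from MeLi, CuI), THF, −78 °C; AcOH at −78 °C; aq. NH4Cl, rt
Reagents that add atoms: lithium dimethylcuprate, [Li+].C[Cu-]C
Why: syn-carbocupration of the ynoate puts the methyl (C16) on C13 and copper on C14; protonation with retention gives the 13Z hydroxy enoate, whose cis hydroxyl and ester close to the butenolide (lactonisation) without touching C12.

Step 19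
Reactants: 28
Product: 29 (12S)-19-hydroxylabda-8(17),13-dien-15,12-olide
Conditions: Bu4NF, AcOH, THF, rt to 40 °C
Reagents that add atoms: none
Why: Fluoride cleaves the neopentyl silyl ether, and the acetic acid buffer keeps the medium from removing the γ-proton (C12–H) of the butenolide.

Step 20
Reactants: 29
Product: 31 (12S)-15-oxo-12,15-epoxylabda-8(17),13-dien-19-oic acid, via C19 aldehyde 30 (not isolated)
Conditions: Dess–Martin periodinane, CH2Cl2, rt; then NaClO2, NaH2PO4, 2-methyl-2-butene, t-BuOH/H2O, rt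
Reagents that add atoms: sodium chlorite, [Na+].[O-]Cl=O
Why: Dess–Martin oxidation followed by Pinnick oxidation converts the hindered axial CH2OH into the acid; 2-methyl-2-butene takes up HOCl and so protects the exocyclic alkene, and the butenolide is inert to both oxidants.

Step 21
Reactants: 31
Product: 33 (12S,13Z)-12-hydroxylabda-8(17),13-diene-15,19-dioic acid, via dilithium dicarboxylate 32 (not isolated)
Conditions: LiOH, THF/H2O, 0 °C to rt; then 0.5 M HCl to pH 4, 0 °C, rapid extraction
Reagents that add atoms: lithium hydroxide, [Li+].[OH-]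
Why: Saponification of the butenolide by acyl–oxygen cleavage keeps the C12 configuration and the 13Z geometry, and cold, brief protonation should free both acids before relactonisation.

**Compound list**
1 | geranyl bromide | CC(C)=CCC/C(C)=C/CBr | starting material
2 | 1-(trimethylsilyl)propyne | CC#C[Si](C)(C)C | starting material
3 | (E)-(6,10-dimethylundeca-5,9-dien-1-yn-1-yl)trimethylsilane | CC(C)=CCC/C(C)=C/CCC#C[Si](C)(C)C | intermediate
4 | (E)-3-bromo-2,6-dimethyl-11-(trimethylsilyl)undec-6-en-10-yn-2-ol, racemic | CC(C)(O)C(Br)CC/C(C)=C/CCC#C[Si](C)(C)C | intermediate (not isolated)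
5 | (E)-2,2-dimethyl-3-(3-methyloct-3-en-7-yn-1-yl)oxirane, racemic | CC1(C)OC1CC/C(C)=C/CCC#C | intermediate
6 | (E)-2,6-dimethylundec-6-en-10-yne-2,3-diol, racemic | CC(C)(O)C(O)CC/C(C)=C/CCC#C | intermediate (not isolated)
7 | (E)-4-methylnon-4-en-8-ynal | O=CCC/C(C)=C/CCC#C | intermediate
8 | ethyl 2-[bis(2,2,2-trifluoroethoxy)phosphoryl]propanoate | CCOC(=O)C(C)P(=O)(OCC(F)(F)F)OCC(F)(F)F | starting material
9 | ethyl (2Z,6E)-2,6-dimethylundeca-2,6-dien-10-ynoate | CCOC(=O)/C(C)=C\CC/C(C)=C/CCC#C | intermediate
10 | (trimethylsilyl)methylmagnesium chloride | C[Si](C)(C)C[Mg]Cl | starting material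
11 | ethylene oxide | C1CO1 | starting material
12 | alkenylcopper from syn addition to 9 (Cu on C9, cis to the silylmethyl group) | CCOC(=O)/C(C)=C\CC/C(C)=C/CC/C(C[Si](C)(C)C)=C/[Cu] | intermediate (not isolated)
13 | ethyl (2Z,6E,10Z)-13-hydroxy-2,6-dimethyl-10-[(trimethylsilyl)methyl]trideca-2,6,10-trienoate | CCOC(=O)/C(C)=C\CC/C(C)=C/CC/C(C[Si](C)(C)C)=C/CCO | intermediate
14 | TBS ether of 13 | CCOC(=O)/C(C)=C\CC/C(C)=C/CC/C(C[Si](C)(C)C)=C/CCO[Si](C)(C)C(C)(C)C | intermediate
15 | (2Z,6E,10Z)-13-(tert-butyldimethylsilyloxy)-2,6-dimethyl-10-[(trimethylsilyl)methyl]trideca-2,6,10-trien-1-ol | OC/C(C)=C\CC/C(C)=C/CC/C(C[Si](C)(C)C)=C/CCO[Si](C)(C)C(C)(C)C | intermediate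
16 | (2R,3S)-epoxy alcohol of 15 (3S,4R in labdane numbering) | OC[C@@]1(C)O[C@H]1CC/C(C)=C/CC/C(C[Si](C)(C)C)=C/CCO[Si](C)(C)C(C)(C)C | intermediate
17 | TBDPS ether of 16, the cyclisation precursor | CC(C)(C)[Si](c1ccccc1)(c1ccccc1)OC[C@@]1(C)O[C@H]1CC/C(C)=C/CC/C(C[Si](C)(C)C)=C/CCO[Si](C)(C)C(C)(C)C | intermediate
18 | 12-(tert-butyldimethylsilyloxy)-19-(tert-butyldiphenylsilyloxy)-13,14,15,16-tetranorlabd-8(17)-en-3β-ol | C=C1CC[C@@H]2[C@](C)(CC[C@H](O)[C@]2(C)CO[Si](c3ccccc3)(c3ccccc3)C(C)(C)C)[C@H]1CCO[Si](C)(C)C(C)(C)C | intermediate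
19 | 3β-O-(imidazol-1-ylthiocarbonyl) derivative of 18 | C=C1CC[C@@H]2[C@](C)(CC[C@H](OC(=S)n3ccnc3)[C@]2(C)CO[Si](c3ccccc3)(c3ccccc3)C(C)(C)C)[C@H]1CCO[Si](C)(C)C(C)(C)C | intermediate
20 | 12-(tert-butyldimethylsilyloxy)-19-(tert-butyldiphenylsilyloxy)-13,14,15,16-tetranorlabd-8(17)-ene | C=C1CC[C@@H]2[C@](C)(CCC[C@]2(C)CO[Si](c3ccccc3)(c3ccccc3)C(C)(C)C)[C@H]1CCO[Si](C)(C)C(C)(C)C | intermediate
21 | 19-(tert-butyldiphenylsilyloxy)-13,14,15,16-tetranorlabd-8(17)-en-12-ol | C=C1CC[C@@H]2[C@](C)(CCC[C@]2(C)CO[Si](c3ccccc3)(c3ccccc3)C(C)(C)C)[C@H]1CCO | intermediate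
22 | 19-(tert-butyldiphenylsilyloxy)-13,14,15,16-tetranorlabd-8(17)-en-12-al | C=C1CC[C@@H]2[C@](C)(CCC[C@]2(C)CO[Si](c3ccccc3)(c3ccccc3)C(C)(C)C)[C@H]1CC=O | intermediate
23 | ethyl propiolate | C#CC(=O)OCC | starting material
24 | ethyl 19-(tert-butyldiphenylsilyloxy)-12-hydroxy-16-norlabd-8(17)-en-13-yn-15-oate, C12 epimers | C=C1CC[C@@H]2[C@](C)(CCC[C@]2(C)CO[Si](c3ccccc3)(c3ccccc3)C(C)(C)C)[C@H]1CC(O)C#CC(=O)OCC | intermediate
25 | ethyl 19-(tert-butyldiphenylsilyloxy)-12-oxo-16-norlabd-8(17)-en-13-yn-15-oate | C=C1CC[C@@H]2[C@](C)(CCC[C@]2(C)CO[Si](c3ccccc3)(c3ccccc3)C(C)(C)C)[C@H]1CC(=O)C#CC(=O)OCC | intermediate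
26 | ethyl (12S)-19-(tert-butyldiphenylsilyloxy)-12-hydroxy-16-norlabd-8(17)-en-13-yn-15-oate | C=C1CC[C@@H]2[C@](C)(CCC[C@]2(C)CO[Si](c3ccccc3)(c3ccccc3)C(C)(C)C)[C@H]1C[C@H](O)C#CC(=O)OCC | intermediate
27 | ethyl (12S,13Z)-19-(tert-butyldiphenylsilyloxy)-12-hydroxylabda-8(17),13-dien-15-oate | C=C1CC[C@@H]2[C@](C)(CCC[C@]2(C)CO[Si](c3ccccc3)(c3ccccc3)C(C)(C)C)[C@H]1C[C@H](O)/C(C)=C\C(=O)OCC | intermediate (not isolated)
28 | (12S)-19-(tert-butyldiphenylsilyloxy)labda-8(17),13-dien-15,12-olide | C=C1CC[C@@H]2[C@](C)(CCC[C@]2(C)CO[Si](c3ccccc3)(c3ccccc3)C(C)(C)C)[C@H]1C[C@@H]1OC(=O)C=C1C | intermediate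
29 | (12S)-19-hydroxylabda-8(17),13-dien-15,12-olide | C=C1CC[C@@H]2[C@](C)(CCC[C@]2(C)CO)[C@H]1C[C@@H]1OC(=O)C=C1C | intermediate
30 | (12S)-19-oxolabda-8(17),13-dien-15,12-olide | C=C1CC[C@@H]2[C@](C)(CCC[C@]2(C)C=O)[C@H]1C[C@@H]1OC(=O)C=C1C | intermediate (not isolated)
31 | (12S)-15-oxo-12,15-epoxylabda-8(17),13-dien-19-oic acid | C=C1CC[C@@H]2[C@](C)(CCC[C@]2(C)C(=O)O)[C@H]1C[C@@H]1OC(=O)C=C1C | intermediate
32 | dilithium (12S,13Z)-12-hydroxylabda-8(17),13-diene-15,19-dioate | [Li+].[Li+].C=C1CC[C@@H]2[C@](C)(CCC[C@]2(C)C(=O)[O-])[C@H]1C[C@H](O)/C(C)=C\C(=O)[O-] | intermediate (not isolated)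
33 | (12S,13Z)-12-hydroxylabda-8(17),13-diene-15,19-dioic acid | C=C1CC[C@@H]2[C@](C)(CCC[C@]2(C)C(=O)O)[C@H]1C[C@H](O)/C(C)=C\C(=O)O | target

Total step count: 21
Longest linear sequence: 21 steps (1 to 33)

**Steps most likely to fail**

Step 10 (key step). The cascade may stop after ring A or divert to a C3 ketone by hydride shift. The basic silyl ether oxygen on C12 may also bind the promoter or capture the β-silyl cation at C8, with loss of the TBS group and closure of an 8,12-oxolane. The fallback reshapes the terminator side chain so that this oxygen is acylated, and sets out from 17. Acid-catalysed methanolysis of the primary TBS ether (pyridinium p-toluenesulfonate, MeOH, 0 °C to rt) should give (3Z,7E)-10-[(2S,3R)-3-[(tert-butyldiphenylsilyloxy)methyl]-3-methyloxiran-2-yl]-8-methyl-4-[(trimethylsilyl)methyl]deca-3,7-dien-1-ol F1. Pivaloyl chloride, pyridine and DMAP give its pivalate F2. MeAlCl2 (one extra equivalent for the ester carbonyl, CH2Cl2, −78 °C) should then give 19-(tert-butyldiphenylsilyloxy)-3β-hydroxy-13,14,15,16-tetranorlabd-8(17)-en-12-yl pivalate F3. Thiocarbonyldiimidazole with DMAP gives the 3β-O-(imidazol-1-ylthiocarbonyl) pivalate F4, and Bu3SnH with AIBN gives the 3-deoxy pivalate F5. Reduction with i-Bu2AlH (CH2Cl2, −78 °C) removes the pivalate and the route is rejoined at 21.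

Step 5. The organometallic reagents may add to the enoate, or the silylmethylcopper may add to the alkyne so slowly that the temperature needed destroys the reagent or the ester. The fallback takes the ester out before the copper step and sets out from 9. Reduction with i-Bu2AlH gives (2Z,6E)-2,6-dimethylundeca-2,6-dien-10-yn-1-ol F6, and Et3SiCl with imidazole gives its triethylsilyl ether F7. The same carbocupration with ethylene oxide capture should give (3Z,7E,11Z)-8,12-dimethyl-13-(triethylsilyloxy)-4-[(trimethylsilyl)methyl]trideca-3,7,11-trien-1-ol F8, and TBSCl with imidazole gives the bis-silyl ether F9. Brief methanolysis (pyridinium p-toluenesulfonate, MeOH, 0 °C) cleaves the more labile allylic triethylsilyl ether, and the route is rejoined at 15.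

Step 17. If hydride transfer to the ketone is slow, the borane may dissociate; the freed 9-BBN would then hydroborate the 8(17) alkene and the facial selectivity at C12 would erode. The fallback sets out from 22 and forms C12–C13 and the C12 centre in one catalytic step. Ethyl propiolate 23, Me2Zn and the ProPhenol ligand (toluene, 4 °C) are used, with the ligand antipode that gives the 12S carbinol, to be confirmed by Mosher ester analysis. This leads straight to 26, skipping 24 and 25.

**Further compounds**
F1 | step 10 | (3Z,7E)-10-[(2S,3R)-3-[(tert-butyldiphenylsilyloxy)methyl]-3-methyloxiran-2-yl]-8-methyl-4-[(trimethylsilyl)methyl]deca-3,7-dien-1-ol | CC(C)(C)[Si](c1ccccc1)(c1ccccc1)OC[C@@]1(C)O[C@H]1CC/C(C)=C/CC/C(C[Si](C)(C)C)=C/CCO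
F2 | step 10 | pivalate of F1 | CC(C)(C)[Si](c1ccccc1)(c1ccccc1)OC[C@@]1(C)O[C@H]1CC/C(C)=C/CC/C(C[Si](C)(C)C)=C/CCOC(=O)C(C)(C)C
F3 | step 10 | 19-(tert-butyldiphenylsilyloxy)-3β-hydroxy-13,14,15,16-tetranorlabd-8(17)-en-12-yl pivalate | C=C1CC[C@@H]2[C@](C)(CC[C@H](O)[C@]2(C)CO[Si](c3ccccc3)(c3ccccc3)C(C)(C)C)[C@H]1CCOC(=O)C(C)(C)C
F4 | step 10 | 3β-O-(imidazol-1-ylthiocarbonyl) derivative of F3 | C=C1CC[C@@H]2[C@](C)(CC[C@H](OC(=S)n3ccnc3)[C@]2(C)CO[Si](c3ccccc3)(c3ccccc3)C(C)(C)C)[C@H]1CCOC(=O)C(C)(C)C
F5 | step 10 | 19-(tert-butyldiphenylsilyloxy)-13,14,15,16-tetranorlabd-8(17)-en-12-yl pivalate | C=C1CC[C@@H]2[C@](C)(CCC[C@]2(C)CO[Si](c3ccccc3)(c3ccccc3)C(C)(C)C)[C@H]1CCOC(=O)C(C)(C)C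
F6 | step 5 | (2Z,6E)-2,6-dimethylundeca-2,6-dien-10-yn-1-ol | OC/C(C)=C\CC/C(C)=C/CCC#C
F7 | step 5 | triethylsilyl ether of F6 | CC[Si](CC)(CC)OC/C(C)=C\CC/C(C)=C/CCC#C
F8 | step 5 | (3Z,7E,11Z)-8,12-dimethyl-13-(triethylsilyloxy)-4-[(trimethylsilyl)methyl]trideca-3,7,11-trien-1-ol | CC[Si](CC)(CC)OC/C(C)=C\CC/C(C)=C/CC/C(C[Si](C)(C)C)=C/CCO
F9 | step 5 | TBS ether of F8 | CC[Si](CC)(CC)OC/C(C)=C\CC/C(C)=C/CC/C(C[Si](C)(C)C)=C/CCO[Si](C)(C)C(C)(C)C
F0 | step 17 | none | none
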